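**Retrosynthetic overview**
1. Pestalone C ⇒ the iodo-tetraphenol plus a prenylstannane. The acid-sensitive prenyl group goes on last, at C–I and not at C–Br.
2. Iodo-tetraphenol ⇒ its tetramethyl ether, by global O-demethylation while no alkene is present.
3. Key disconnection: the tetra-ortho-substituted 2-aroylbenzaldehyde ⇒ an N-acylhydrazone, so the two rings are joined through a C=N bond. Oxidation then closes two C–O bonds (hydrazide O to the CH carbon, phenol O to the acyl carbon). These two bonds remain in the product as the aldehyde and ketone C=O after N2 leaves and the ring A carbon shifts from O to C.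
4. Hydrazone ⇒ 2-hydroxy-3-iodo-4,6-dimethoxybenzaldehyde (one iodination) plus 3-bromo-2,6-dimethoxy-4-methylbenzohydrazide (from 3,5-dimethoxytoluene by lithiation/CO2, bromination and hydrazide formation).
5. Rings: both benzene rings are bought. The only ring made is a transient azo-bridged 1,3-benzodioxin, formed and destroyed in the key step.

Assumption: the target has no stereocentre and its aryl–carbonyl bonds rotate freely, so it is achiral and the structure as drawn is the compound to be made.

**Step 1**
Reactants: 1 2-hydroxy-4,6-dimethoxybenzaldehyde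
Product: 2 2-hydroxy-3-iodo-4,6-dimethoxybenzaldehyde
Conditions: NIS (1.05 equiv), TFA (0.3 equiv), MeCN, 0 °C → rt, dark
Reagents that add atoms: N-iodosuccinimide, O=C1CCC(=O)N1I
Why: Electrophilic aromatic iodination goes to C3 because it is ortho to the free phenol, para to the 6-methoxy group and less crowded than C5 (which lies between two methoxy groups), the same site at which 2-hydroxy-4,6-dimethoxyaryl carbonyl compounds are known to be halogenated.

**Step 2**
Reactants: 3 3,5-dimethoxytoluene
Product: 5 2,6-dimethoxy-4-methylbenzoic acid, via aryllithium 4 (not isolated)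
Conditions: n-BuLi (1.1 equiv), THF, 0 °C → rt, 2 h; CO2 (gas), −78 °C → rt; 1 M HCl
Reagents that add atoms: carbon dioxide, O=C=O
Why: Directed ortho-metalation followed by carboxylation works because the proton between the two methoxy groups is the most acidic and doubly coordinated site, so lithiation occurs only there and CO2 traps the aryllithium.

**Step 3**
Reactants: 5 2,6-dimethoxy-4-methylbenzoic acid
Product: 6 3-bromo-2,6-dimethoxy-4-methylbenzoic acid
Conditions: NBS (1.0 equiv), MeCN, 0 °C → rt, dark
Reagents that add atoms: N-bromosuccinimide, O=C1CCC(=O)N1Br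
Why: Electrophilic aromatic bromination is clean because the two open positions are equivalent (ortho/para to the methoxy groups), the first bromine slows a second attack, and the same monobromination is routine for 2,6-dimethoxybenzoic acid.

**Step 4**
Reactants: 6 3-bromo-2,6-dimethoxy-4-methylbenzoic acid
Product: 8 3-bromo-2,6-dimethoxy-4-methylbenzohydrazide, via acid chloride 7 (not isolated)
Conditions: (COCl)2 (1.3 equiv), DMF (cat.), CH2Cl2, 0 °C → rt, evaporate; add slowly to N2H4·H2O (6 equiv), THF, 0 °C
Reagents that add atoms: hydrazine (used as the monohydrate), NN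
Why: Acid chloride formation and N-acylation (nucleophilic acyl substitution) succeed because 2,6-dialkoxybenzoyl chlorides are stable yet acylate small alpha-effect nucleophiles cleanly, and inverse addition into excess hydrazine prevents double acylation.

**Step 5**
Reactants: 2 2-hydroxy-3-iodo-4,6-dimethoxybenzaldehyde; 8 3-bromo-2,6-dimethoxy-4-methylbenzohydrazide
Product: 11 2-(3-bromo-2,6-dimethoxy-4-methylbenzoyl)-3-iodo-4,6-dimethoxybenzaldehyde, via acylhydrazone 9 (not isolated), via azo-bridged benzodioxin 10 (not isolated)
Conditions: THF, AcOH (10 mol %), 4 Å MS, 60 °C, 6 h; cool to 0 °C; Pb(OAc)4 (1.2 equiv), 0 °C → rt, 2 h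
Reagents that add atoms: none
Why: Proposed new method: a one-flask condensation/oxidative nitrogen extrusion that replaces a phenolic OH by a di-ortho-substituted aroyl group; acid-catalysed condensation forms the C=N bond of 9, Pb(OAc)4 oxidises its N–H, the hydrazide oxygen closes onto the former CH=N carbon and the neighbouring phenol oxygen onto the acyl carbon (two C–O bonds, bicycle 10), loss of N2 leaves a carbonyl ylide that opens to the free aldehyde and an aryloxy(aryl)carbene, and a 1,2-shift of the ring A carbon from oxygen to the carbene carbon (ipso attack helped by the ortho formyl group) gives the ketone in a unimolecular three-centre step that is little affected by the four ortho substituents that block bimolecular ketone syntheses; the closest known reaction type is the lead tetraacetate oxidation of salicylaldehyde and 2-hydroxyaryl ketone N-acylhydrazones to 2-acylbenzaldehydes and 1,2-diacylbenzenes, which has not been shown for a di-ortho-substituted aroyl hydrazide, for a phenol flanked by a halogen, for a tetra-ortho-substituted benzophenone or without isolation of the hydrazone.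

**Step 6**
Reactants: 11 2-(3-bromo-2,6-dimethoxy-4-methylbenzoyl)-3-iodo-4,6-dimethoxybenzaldehyde
Product: 12 2-(3-bromo-2,6-dihydroxy-4-methylbenzoyl)-4,6-dihydroxy-3-iodobenzaldehyde
Conditions: BBr3 (10 equiv), CH2Cl2, −78 °C → rt, 12 h; ice/H2O
Reagents that add atoms: none
Why: In this Lewis acid aryl methyl ether cleavage (BBr3 demethylation), three of the four methoxy groups are ortho to a carbonyl and cleave by chelation, excess reagent at room temperature removes the fourth, and the aryl halides, ketone and aldehyde survive because no acid-sensitive alkene is present yet.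

**Step 7**
Reactants: 12 2-(3-bromo-2,6-dihydroxy-4-methylbenzoyl)-4,6-dihydroxy-3-iodobenzaldehyde; 13 tributyl(3-methylbut-2-en-1-yl)stannane
Product: 14 pestalone C, 2-(3-bromo-2,6-dihydroxy-4-methylbenzoyl)-4,6-dihydroxy-3-(3-methylbut-2-en-1-yl)benzaldehyde
Conditions: 13 (1.5 equiv), Pd2(dba)3 (2.5 mol %), AsPh3 (20 mol %), NMP, 50 °C, dark
Reagents that add atoms: none
Why: In this Stille cross-coupling, zerovalent palladium inserts into the weak C–I bond much faster than into the electron-rich, doubly flanked C–Br bond, the neutral base-free medium spares the free phenols and the base-sensitive 2-aroylbenzaldehyde, and reductive elimination at the unsubstituted terminus of the prenyl-palladium species gives the linear prenyl arene.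

**Compound list**
1 | 2-hydroxy-4,6-dimethoxybenzaldehyde | COc1cc(O)c(C=O)c(OC)c1 | starting material
2 | 2-hydroxy-3-iodo-4,6-dimethoxybenzaldehyde | COc1cc(OC)c(C=O)c(O)c1I | intermediate
3 | 3,5-dimethoxytoluene (1,3-dimethoxy-5-methylbenzene) | COc1cc(C)cc(OC)c1 | starting material
4 | (2,6-dimethoxy-4-methylphenyl)lithium | [Li]c1c(OC)cc(C)cc1OC | intermediate
5 | 2,6-dimethoxy-4-methylbenzoic acid | COc1cc(C)cc(OC)c1C(=O)O | intermediate
6 | 3-bromo-2,6-dimethoxy-4-methylbenzoic acid | COc1cc(C)c(Br)c(OC)c1C(=O)O | intermediate
7 | 3-bromo-2,6-dimethoxy-4-methylbenzoyl chloride | COc1cc(C)c(Br)c(OC)c1C(=O)Cl | intermediate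
8 | 3-bromo-2,6-dimethoxy-4-methylbenzohydrazide | COc1cc(C)c(Br)c(OC)c1C(=O)NN | intermediate
9 | (E)-3-bromo-N'-(2-hydroxy-3-iodo-4,6-dimethoxybenzylidene)-2,6-dimethoxy-4-methylbenzohydrazide | COc1cc(C)c(Br)c(OC)c1C(=O)N/N=C/c1c(O)c(I)c(OC)cc1OC | intermediate
10 | 2-(3-bromo-2,6-dimethoxy-4-methylphenyl)-9-iodo-6,8-dimethoxy-2,5-dihydro-2,5-epoxy-1,3,4-benzoxadiazepine (racemate, bridgehead configuration fixed by the bicycle) | COc1cc(OC)c2c(c1I)OC1(N=NC2O1)c1c(OC)cc(C)c(Br)c1OC | intermediate
11 | 2-(3-bromo-2,6-dimethoxy-4-methylbenzoyl)-3-iodo-4,6-dimethoxybenzaldehyde | COc1cc(OC)c(C=O)c(C(=O)c2c(OC)cc(C)c(Br)c2OC)c1I | intermediate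
12 | 2-(3-bromo-2,6-dihydroxy-4-methylbenzoyl)-4,6-dihydroxy-3-iodobenzaldehyde | Oc1cc(O)c(C=O)c(C(=O)c2c(O)cc(C)c(Br)c2O)c1I | intermediate
13 | tributyl(3-methylbut-2-en-1-yl)stannane | CCCC[Sn](CCCC)(CCCC)CC=C(C)C | starting material
14 | pestalone C | CC(C)=CCc1c(O)cc(O)c(C=O)c1C(=O)c1c(O)cc(C)c(Br)c1O | target

**Step count**
- Total steps: 7.
- Longest linear sequence: 6 (steps 2 to 7, from 3 to 14).

**Steps most likely to fail**

Step 5 (the proposed new step). The crowded acyl carbon may not be captured by the iodine-flanked phenol, and the oxidised hydrazone may instead aromatise to a 1,3,4-oxadiazole. The fallback uses known chemistry, sets out from 4 and comes back at 11. Bought 3,5-dimethoxybenzoic acid is hydroxymethylated and lactonised (aq. HCHO, conc. HCl, AcOH, 90 °C) to 4,6-dimethoxyphthalide F1. This is iodinated (NIS, TFA, MeCN) para to the 4-methoxy group to 7-iodo-4,6-dimethoxyphthalide F2. Aryllithium 4 is transmetalated with MgBr2·OEt2 to (2,6-dimethoxy-4-methylphenyl)magnesium bromide F3, which does not exchange with the aryl iodide. F3 opens the lactone of F2 (THF, 0 °C → 40 °C) to [2-(hydroxymethyl)-6-iodo-3,5-dimethoxyphenyl](2,6-dimethoxy-4-methylphenyl)methanone F4. MnO2 (CH2Cl2, rt) oxidises the benzylic alcohol to 2-(2,6-dimethoxy-4-methylbenzoyl)-3-iodo-4,6-dimethoxybenzaldehyde F5. NBS (1.0 equiv, MeCN, 0 °C) then brominates the only activated open position, on ring B, to give 11.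

Step 7. The iodide is flanked by OH and the aroyl group, the phenols are free, and a branched (reverse prenyl) isomer could form. The fallback sets out from 12 and comes back at 14. Stille coupling with the smaller, regiochemically unambiguous allyltributylstannane (same palladium system) gives 3-allyl-2-(3-bromo-2,6-dihydroxy-4-methylbenzoyl)-4,6-dihydroxybenzaldehyde F6. Olefin cross-metathesis with excess 2-methylbut-2-ene and the second-generation Grubbs catalyst (CH2Cl2, 40 °C) then converts the allyl group into the prenyl group of 14.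

Step 6. The 2-aroylbenzaldehyde unit may degrade under BBr3, or the methoxy group para to the aldehyde may resist cleavage. The fallback sets out from 11 and comes back at 12. Hard acid/soft nucleophile cleavage (AlCl3, EtSH, CH2Cl2, 0 °C → rt) removes all four methyl groups and at the same time masks the aldehyde. The product is {2-[bis(ethylsulfanyl)methyl]-3,5-dihydroxy-6-iodophenyl}(3-bromo-2,6-dihydroxy-4-methylphenyl)methanone F7. Thioacetal exchange with glyoxylic acid (AcOH, cat. HCl, rt) then releases the aldehyde of 12 under mildly acidic, non-basic conditions.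

**Further compounds**
F1 | step 5 | 4,6-dimethoxyphthalide (4,6-dimethoxy-2-benzofuran-1(3H)-one) | COc1cc(OC)c2COC(=O)c2c1
F2 | step 5 | 7-iodo-4,6-dimethoxyphthalide | COc1cc(OC)c2COC(=O)c2c1I
F3 | step 5 | (2,6-dimethoxy-4-methylphenyl)magnesium bromide | COc1cc(C)cc(OC)c1[Mg]Br
F4 | step 5 | [2-(hydroxymethyl)-6-iodo-3,5-dimethoxyphenyl](2,6-dimethoxy-4-methylphenyl)methanone | COc1cc(OC)c(CO)c(C(=O)c2c(OC)cc(C)cc2OC)c1I
F5 | step 5 | 2-(2,6-dimethoxy-4-methylbenzoyl)-3-iodo-4,6-dimethoxybenzaldehyde | COc1cc(OC)c(C=O)c(C(=O)c2c(OC)cc(C)cc2OC)c1I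
F6 | step 7 | 3-allyl-2-(3-bromo-2,6-dihydroxy-4-methylbenzoyl)-4,6-dihydroxybenzaldehyde | C=CCc1c(O)cc(O)c(C=O)c1C(=O)c1c(O)cc(C)c(Br)c1O
F7 | step 6 | {2-[bis(ethylsulfanyl)methyl]-3,5-dihydroxy-6-iodophenyl}(3-bromo-2,6-dihydroxy-4-methylphenyl)methanone | CCSC(SCC)c1c(O)cc(O)c(I)c1C(=O)c1c(O)cc(C)c(Br)c1O
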